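Stirring this flask on to 15 d is worth doing only if product can still rise, so the quantity to reckon first is the product ceiling: the equivalents of solid reagent read as percent of the substrate charged, on the assumption that each product takes one partner, 80.0%. The partner is what the solid reagent puts into solution.

the same everywhere: substrate 0.50 M
- epsilon: solid reagent 0.80 equiv; initiator 0.73 mol%; the very flask that is asked about, followed so far
- gamma: solid reagent 0.80 equiv; initiator 1.5 mol%; run made earlier
- flask: solid reagent 0.800 equiv; initiator 0.73 mol%; time 15 d

- epsilon (time / d: product / %, substrate / %): 0.625: 59.0, 40.6; 2.08: 79.8, 19.5; 4.00: 80.0, 18.4; 5.00: 80.1, 18.1; 8.00: 79.4, 19.4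
- gamma (time / d: product / %, substrate / %): 1.25: 79.9, 18.5; 4.00: 80.9, 17.6; 8.00: 79.1, 18.2; 10.0: 80.5, 17.4; 15.0: 79.5, 17.0

(each reading ± 0.5 percentage points)

- as a solid, counted per litre of solution: solid reagent
- at the start none of the solid reagent is in solution
- the reaction counts as stopped when no species that holds the substrate changes by six tenths of a point or more over the second half of the time

- at 15 d, what has stopped the reaction, if anything has (for what has run out or reacted, a solid counts together with what of it has only dissolved) (it is still moving / the partner has run out first / all of the substrate has reacted)
- amount of product at 15 d, in percent of the substrate charged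

Read down the epsilon table, product climbs from 59.0% at 0.625 d to 79.8% at 2.08 d, then reads 80.1% at 5.00 d and 79.4% at 8.00 d, a flat line within the scatter of 0.5 percentage points, although substrate still reads 19.4%. So substrate is not what halts this flask. The gamma table, at 1.5 mol% of initiator, has 79.9% at 1.25 d and 79.5% at 15.0 d, so its plateau stands level with that of epsilon, and both sit on the ceiling. My own reckoning is therefore 80.0% of product, with the partner as limiting reagent.

The forecast agrees, with 80% and the verdict the partner has run out first, reasoning that “the partner, counting solid and dissolved together, has been used up first”.

The flask gives 80.0% of product at 15 d, and the verdict the partner has run out first.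

    initiator → 2 initiating radical (k = 3.30 × 10⁻⁴ min⁻¹)
    substrate + initiating radical → capped initiator + first chain carrier (k = 15000 L mol⁻¹ s⁻¹)
    partner + first chain carrier → product + second chain carrier (k = 93000 L mol⁻¹ min⁻¹)
    substrate + second chain carrier → released group + first chain carrier (k = 1.50 × 10⁵ L mol⁻¹ min⁻¹)
    first chain carrier → ended carrier (k = 51.0 min⁻¹)
    2 second chain carrier → ended chains (k = 2.00 × 10⁸ L mol⁻¹ s⁻¹)
    solid reagent ⇌ partner, rate k7*(cs7 - [partner]) while solid is left; crystals form when [partner] > cs7 (solubility = 0.360 M, k = 0.0110 min⁻¹)

In this flask the solid reagent stood at 0% of its charge and the partner at 0.00753 M by 1.50 d, while the two chain steps ran: the midpoint of the partner step's turnover came at 0.345 d, and 99.9% of the substrate step's turnover stood behind it at 3.00 d. At 15 d the share of partner left is 0%, substrate stands at 18.8%, and product sits on the ceiling. A neighbouring flask, charged with 0.200 equiv of solid reagent, has a ceiling of 20.0% and stands at 20.0% of product, with 79% of its substrate left.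

(The numbers in the tables were computed on assumed constants.)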